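# Proposed total synthesis of CNP0497637.1 by B-alkyl Suzuki closure of ring B

## Structural features

The target is a tetracycle, numbered here as a caryophyllane. Gem-dimethylcyclobutane ring A is trans-fused through C1 and C9 to nine-membered carbocycle B, which carries an exocyclic methylene on C8, the carbon next to C9. Ring B shares its C4–C5 bond with dihydropyran ring C, and ring C is fused to ring D, a dearomatised acylphloroglucinol (an enolised β-triketone with a gem-dimethyl carbon and an isobutyryl group). The four stereocentres form two adjacent pairs, C1 (R)/C9 (S) on the cyclobutane and C4 (S)/C5 (R) at the B/C fusion, where the C4 methyl and the C5 hydrogen are anti. The pairs are separated by the C2–C3 and C6–C7 methylene bridges, so neither can be trusted to control the other in an open chain. C4 bears oxygen, a methyl group and two primary alkyl arms, so a method that must tell methyl from CH2R by size is weak; a stereospecific addition to an alkene of defined geometry is the safe way to set it. Fragile groups are the exocyclic alkene beside the strained cyclobutane (acid-induced cationic rearrangement), the tertiary C4–O ether, the vinylogous acid of ring D, and the C9 hydrogen whenever C8 is a carbonyl. The real difficulty is the nine-membered ring together with the correct relative configuration of the two stereo pairs. The key step uses the fact that C8 is an sp2 carbon attached to the C7H2–C6H2–C5 unit. The C7–C8 bond is therefore an sp3–sp2 bond that a vinyl group on C5 and a 2-alkenyl electrophile on C9 can form, with the methylene left in place.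

## Logic of the disconnections

**36 ⇒ 34.** The two C8–CH3 bonds of ring D are cut. 36 is the dearomatised form of an acylphloroglucinol, and C8 is the only unsubstituted ring carbon of 34. The gain is that ring D becomes a flat arene that tolerates organometallic chemistry, so the sensitive triketone arrives last. The forward step must alkylate carbon twice at the same position and not oxygen.

**34 ⇒ 33 ⇒ 30 + 31.** The aryl C6–acyl bond is cut after re-masking the phenols as acetals. C6 lies between both acetal oxygens and is the best site for directed metalation. The gain is that 30 has no carbonyl and no hydroxyl group. The forward step needs lithiation at C6 and not C8, and a single addition to 31.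

**30 ⇒ 28 (key).** The C7–C8 bond of ring B is cut, giving a vinyl group on C5 and an alkenyl triflate on C9. This removes the medium ring and leaves the exocyclic methylene as the residue of the electrophile. The forward step must close a nine-membered ring faster than it oligomerises, and the borane must touch only the vinyl group.

**28 ⇒ 26 ⇒ 23.** The C8–O bond of the enol triflate is cut back to a methyl ketone, and the C8–C13 bond back to an amide. An alkenyl electrophile would not survive the palladium-catalysed fragment union or the hot alkoxide of the etherification, so C8 travels as an inert amide. The ketone stage is also where C9 is equilibrated to trans. The forward steps need one organometallic addition only and kinetic enolisation at the methyl group.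

**23 ⇒ 22.** The aryl C–O bond of ring C is cut. Closing at the arene carbon, and not at C4, cannot scramble the C4 configuration already present in the tertiary alcohol. The forward step needs C–O coupling of a hindered tertiary alkoxide without reaction at the vinyl group.

**22 ⇒ 21 ⇒ 20.** The C5–C6 bond (vinyl to C5) is cut, then both epoxide C–O bonds. Anti addition of oxygen at C4 and vinyl at C5 across the E alkene of 20 sets both centres stereospecifically, and a chiral catalyst sets the absolute sense. Two stereocentres are reduced to one alkene geometry. The forward steps need high face selectivity in the epoxidation and SN2 opening at the secondary carbon with inversion.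

**20 ⇒ 8 + 18.** The C3–C4 sp3–sp2 bond is cut. A B-alkyl coupling carries the geometry of 18 over unchanged, and the vinyl group of 8 is the latent C2–C3 unit. The route becomes convergent, with a terpenoid half and an aromatic half. The alkenyl iodide must react and the aryl bromide must not.

**18 ⇒ 16 ⇒ 15 ⇒ 13 ⇒ 12 ⇒ 11 ⇒ 9.** The C4–I bond is cut (syn hydrometalation of an alkyne), then the benzylic C–C(sp) bond, then functional-group changes, then the formyl–aryl bond. Each step is a standard operation on a simple arene. The demands are metal placement on the methyl-bearing alkyne carbon and formylation next to bromine.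

**8 ⇒ 6 ⇒ 4 ⇒ 2 + 3 ⇒ 1.** The amide C–N bond is cut. The vinyl group and the carboxyl group are then reconnected as an iodomethyl lactone (a reductive fragmentation in reverse). Last, the C9–C10 and C1–C11 bonds are cut ([2+2] cycloaddition). The stereocentre of 1 directs the face and is then excised, and the lactone supplies exactly the two handles needed: carboxyl for C8 and vinyl for C2/C3. The forward step needs head-to-tail regiochemistry and anti facial selectivity. C1 is set for good; C9 is formed cis and corrected at 26.

## Other disconnections considered

**Alternative 1:** The cut removes ring C: the bond from the pyran CH2-derived carbon to ring D and the C4–O bond. It leads back to enal A2 (the caryophyllane skeleton with its C4=C5 alkene kept and a formyl group on C5) and acyl trione A3. In the forward step an amine salt catalyses Knoevenagel condensation to a 1-oxatriene, which closes by oxa-6π electrocyclisation to 2H-pyran A1.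
- In its favour: rings A and B with C1 and C9 could come intact from (−)-β-caryophyllene A4, and ring D arrives complete, so no medium ring is closed and the acylation and methylation end-game disappears. In step economy this is clearly the better plan.
- Against it here: A2 needs a site-defined formylation of A4 that keeps a tetrasubstituted ring alkene. C4 is set only by the conformational preference of the nine-membered ring during a reversible pericyclic closure. A1 still has a C5=CH double bond, which must be reduced chemoselectively (exocyclic methylene and enolised triketone present) and with hydrogen delivered anti to the C4 methyl.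
- Comparison: structurally, the alternative makes the same C4–O bond but leaves C5 unset, while the chosen plan sets C4 and C5 together from one alkene geometry. Mechanistically, it is reversible and substrate-controlled, against reagent-controlled epoxidation, SN2 opening and an irreversible coupling. The two plans are equal in leaving C1/C9 untouched once made.

**Alternative 2:** The cut is made on a chroman-4-one, at the bond from C2 to the side chain and the bond from C3 to an allyl group, leading back to 2-methylchromone A6. In the forward step a copper-catalysed asymmetric conjugate addition of Grignard reagent A7 is followed by trapping of the enolate with allyl bromide A8, giving A5.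
- In its favour: the oxygen-bearing quaternary centre is made catalytically in one flask from a chromone that is a few steps from phloroglucinol. Absolute control at that centre is catalyst-derived, as in the chosen plan, and is reached in fewer steps; on this point the alternative is the equal or the better.
- Against it here: addition to a 2-substituted chromone is a demanding case of the reaction. The C3 configuration relative to C2 rests on the small size difference between methyl and a primary chain, and C3 is epimerisable next to the ketone. Neither the cyclobutane nor ring B exists in A5. Both must still be built from the pentenyl and allyl termini, with C1 and C9 created under remote control at best, and the C4 carbonyl of the chromanone must be removed.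
- Comparison: the chosen plan brings C1/C9 from the chiral pool and fixes the C4/C5 relationship stereospecifically. It is longer up to the chroman, but shorter and more predictable from there to 36.

**Alternative 3:** The cut removes ring A (bonds C9–C10 and C1–C11), leading back to cis nine-membered enone A10 and 3. In the forward step irradiation gives the head-to-tail cycloadduct A9.
- In its favour: the regiochemistry of enone–isobutylene photocycloaddition is well known, and no chiral cyclobutane building block is needed. The C8 ketone of A9 allows base equilibration of C9 to the trans fusion, and methylenation would then give 30 directly. For these last two operations the alternative is the equal of the chosen plan and avoids the enol triflate.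
- Against it here: A10 is itself a nine-membered ring fused to the chroman, so the medium-ring problem is only moved. The face of the cycloaddition, which decides the uncorrectable centre C1, is governed only by transannular effects of C4/C5. Medium-ring enones can isomerise to trans enones on irradiation. The least selective step would be run on the most valuable material, with an electron-rich arene nearby.
- Comparison: the chosen plan uses the same photochemical bond construction, but as its second step on an inexpensive butenolide whose own stereocentre controls the face and is then excised. Overall step counts should be similar.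

Key step: step 17

Remark on the chemistry: ring B is closed from the 2-alkenyl triflate, the pseudohalide counterpart of a 2-bromoalkene with the same carbon skeleton, because it is reached from a methyl ketone by enolate chemistry alone, whereas electrophilic bromine sources would attack the electron-rich arene and the vinyl group.

## Route

Step 1
Reactants: 1 (S)-5-(hydroxymethyl)furan-2(5H)-one
Product: 2 [(2S)-5-oxo-2,5-dihydrofuran-2-yl]methyl 4-methylbenzenesulfonate
Conditions: TsCl, pyridine, CH2Cl2, 0 °C
Reagents that add atoms: 4-toluenesulfonyl chloride, Cc1ccc(cc1)S(Cl)(=O)=O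
Why: Sulfonylation of a primary alcohol; the sulfonate serves both as a bulky face-shielding group for the photocycloaddition and as the leaving group for the later fragmentation, so no separate protecting group is spent.

Step 2
Reactants: 2 butenolide tosylate; 3 isobutylene (2-methylpropene)
Product: 4 [(1R,4S,5R)-6,6-dimethyl-2-oxo-3-oxabicyclo[3.2.0]heptan-4-yl]methyl 4-methylbenzenesulfonate
Conditions: hν (Pyrex filter), 3 (excess), acetone, −40 °C
Reagents that add atoms: none
Why: Triplet-sensitised enone–alkene [2+2] photocycloaddition; 3 should add anti to the sulfonyloxymethyl group and head-to-tail (CH2 to the α-carbon, CMe2 to the β-carbon, as with cyclic enones), which sets the β-carbon (later C1) as R, while the cis α-carbon (later C9) is corrected in step 15. Minor regio- and face isomers are removed at this stage.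

Step 3
Reactants: 4 bicyclic lactone tosylate
Product: 6 (1R,2R)-2-ethenyl-3,3-dimethylcyclobutane-1-carboxylic acid (cis), via iodide 5 (not isolated)
Conditions: NaI, Zn, DMF, 80 °C; aq. HCl work-up
Reagents that add atoms: none
Why: Finkelstein exchange followed by zinc-mediated reductive elimination of the β-acyloxy iodide (the reverse of an iodolactonisation) opens the lactone to a carboxylic acid and a vinyl group in one operation; the directing stereocentre is destroyed and the two ring stereocentres are not touched.

Step 4
Reactants: 6 cis vinyl acid
Product: 8 [(1R,2R)-2-ethenyl-3,3-dimethylcyclobutyl](morpholin-4-yl)methanone, via acid chloride 7 (not isolated)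
Conditions: (COCl)2, DMF (cat.), CH2Cl2, 0 °C; then morpholine (2.5 equiv), −20 °C
Reagents that add atoms: morpholine, C1COCCN1
Why: Acyl chloride formation and aminolysis; the morpholine amide should be inert to 9-BBN at room temperature, to palladium, dioxirane, cuprate and hot alkoxide, and it is later turned into the methyl ketone by one organolithium addition, in the manner of a Weinreb amide.

Step 5
Reactants: 9 5-bromobenzene-1,3-diol
Product: 11 2-bromo-4,6-dihydroxybenzaldehyde, via iminium salt 10 (not isolated)
Conditions: POCl3, DMF, MeCN, 0 °C → rt; then H2O, 50 °C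
Reagents that add atoms: N,N-dimethylformamide, CN(C)C=O; water, O
Why: Vilsmeier–Haack formylation; attack para to one hydroxyl and ortho to the other (the position next to bromine, as with other 5-substituted resorcinols) places CHO, Br and the two oxygens in the pattern needed for C4, C8a, O5 and O7 of the chroman.

Step 6
Reactants: 11 bromo dihydroxy aldehyde
Product: 12 2-bromo-4,6-bis(methoxymethoxy)benzaldehyde
Conditions: MOMCl, i-Pr2NEt, CH2Cl2, 0 → 40 °C
Reagents that add atoms: chloromethyl methyl ether, COCCl
Why: Acetal protection of both phenols (the hydrogen-bonded one needs excess reagent and warming); the methoxymethyl ethers survive every basic and organometallic step and later direct the lithiation.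

Step 7
Reactants: 12 bis-MOM aldehyde
Product: 13 [2-bromo-4,6-bis(methoxymethoxy)phenyl]methanol
Conditions: NaBH4, MeOH–THF, 0 °C
Reagents that add atoms: none
Why: Borohydride reduction of an aryl aldehyde; the aryl bromide and the acetals are not affected.

Step 8
Reactants: 13 benzylic alcohol
Product: 15 1-bromo-2-(chloromethyl)-3,5-bis(methoxymethoxy)benzene, via mesylate 14 (not isolated)
Conditions: MsCl, Et3N, LiCl, THF, 0 °C; used at once without chromatography
Reagents that add atoms: lithium chloride, [Li+].[Cl-]
Why: Mesylation and chloride displacement in the same flask under base-buffered conditions that spare the acetals; the electron-rich benzylic chloride ionises easily and is therefore taken on immediately.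

Step 9
Reactants: 15 benzylic chloride
Product: 16 1-bromo-2-(but-2-yn-1-yl)-3,5-bis(methoxymethoxy)benzene
Conditions: CH3C≡CMgBr, CuBr·SMe2 (10 mol %), THF, 0 °C → rt
Reagents that add atoms: prop-1-ynylmagnesium bromide, CC#C[Mg]Br
Why: Copper-catalysed substitution of a benzylic halide by an alkynyl Grignard reagent; the aryl bromide should not react with the alkynylcopper species at this temperature.

Step 10
Reactants: 16 butynyl arene
Product: 18 1-bromo-2-[(2E)-3-iodobut-2-en-1-yl]-3,5-bis(methoxymethoxy)benzene, via alkenylzirconocene 17 (not isolated)
Conditions: Cp2Zr(H)Cl (1.5 equiv), THF, rt → 40 °C; then I2, 0 °C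
Reagents that add atoms: iodine, II
Why: Hydrozirconation is a syn addition that, after equilibration with the slight excess of hydride, places zirconium on the less hindered methyl-bearing alkyne carbon; iodinolysis proceeds with retention, so iodine is trans and methyl cis to the benzylic CH2, the geometry that later defines C4/C5.

Step 11
Reactants: 8 cis vinyl morpholine amide; 18 (E)-alkenyl iodide
Product: 20 [(1R,2R)-2-[(3E)-5-[2-bromo-4,6-bis(methoxymethoxy)phenyl]-3-methylpent-3-en-1-yl]-3,3-dimethylcyclobutyl](morpholin-4-yl)methanone, via alkyl-9-BBN 19 (not isolated)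
Conditions: 9-BBN, THF, rt; then 18, PdCl2(dppf) (5 mol %), AsPh3, Cs2CO3, DMF–H2O, rt
Reagents that add atoms: none
Why: Anti-Markovnikov hydroboration of the vinyl group and B-alkyl Suzuki–Miyaura coupling with retention of the alkenyl iodide geometry; oxidative addition to the alkenyl iodide is far faster than to the hindered, electron-rich aryl bromide.

Step 12
Reactants: 20 (E)-trisubstituted alkene
Product: 21 [(1R,2R)-2-{2-[(2S,3S)-3-{[2-bromo-4,6-bis(methoxymethoxy)phenyl]methyl}-2-methyloxiran-2-yl]ethyl}-3,3-dimethylcyclobutyl](morpholin-4-yl)methanone
Conditions: ent-Shi ketone (L-fructose-derived, 30 mol %), KHSO5 (as 2KHSO5·KHSO4·K2SO4), K2CO3, Bu4NHSO4, MeCN–CH2(OMe)2–aq. Na2B4O7, 0 °C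
Reagents that add atoms: potassium peroxymonosulfate, [K+].[O-]S(=O)(=O)OO
Why: Shi asymmetric epoxidation of an E trisubstituted alkene through the spiro transition state; the D-fructose-derived ketone is known to give (R,R)-epoxides of this substitution type, so its enantiomer should give the (2S,3S)-epoxide, which fixes C4 as S by catalyst control independent of the remote cyclobutane.

Step 13
Reactants: 21 (2S,3S)-epoxide
Product: 22 [(1R,2R)-2-[(3S,4S)-4-{[2-bromo-4,6-bis(methoxymethoxy)phenyl]methyl}-3-hydroxy-3-methylhex-5-en-1-yl]-3,3-dimethylcyclobutyl](morpholin-4-yl)methanone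
Conditions: CH2=CHMgBr (4 equiv), CuBr·SMe2 (2 equiv), BF3·OEt2, THF–Et2O, −78 → −40 °C
Reagents that add atoms: vinylmagnesium bromide, C=C[Mg]Br
Why: Lewis-acid-assisted cuprate opening of a trisubstituted epoxide at its secondary carbon with inversion (SN2), which leaves the tertiary C–O bond intact; oxygen at C4 and vinyl at C5 end up anti across the former E alkene, which is the anti relationship of the C4 methyl and the C5 hydrogen in the target. The amide should not react with the cuprate.

Step 14
Reactants: 22 tertiary homoallylic alcohol
Product: 23 [(1R,2R)-2-{2-[(2S,3S)-3-ethenyl-5,7-bis(methoxymethoxy)-2-methyl-3,4-dihydro-2H-1-benzopyran-2-yl]ethyl}-3,3-dimethylcyclobutyl](morpholin-4-yl)methanone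
Conditions: NaH, CuBr·SMe2 (1.5 equiv), pyridine, 110 °C
Reagents that add atoms: none
Why: Intramolecular Ullmann-type etherification of a tertiary alkoxide with the ortho aryl bromide closes six-membered ring C at the aryl carbon, so C4 keeps its configuration; copper is chosen because an arylpalladium species would insert into the nearby vinyl group (5-exo Heck).

Step 15
Reactants: 23 chroman morpholine amide (cis cyclobutane)
Product: 26 1-[(1S,2R)-2-{2-[(2S,3S)-3-ethenyl-5,7-bis(methoxymethoxy)-2-methyl-3,4-dihydro-2H-1-benzopyran-2-yl]ethyl}-3,3-dimethylcyclobutyl]ethan-1-one (trans), via lithium aminal alkoxide 24 (not isolated), via cis-ketone 25 (not isolated)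
Conditions: MeLi (3 equiv), THF, −78 → 0 °C; MeOH; then NaOMe, MeOH, rt
Reagents that add atoms: methyllithium, [Li]C
Why: Single addition of the organolithium to the morpholine amide gives a stable tetrahedral adduct that collapses to the methyl ketone on quenching; methoxide then equilibrates the enolisable C9 centre to the thermodynamically preferred trans-1,2-disubstituted cyclobutane (C9 becomes S), while C1 cannot enolise.

Step 16
Reactants: 26 trans methyl ketone
Product: 28 1-[(1S,2R)-2-{2-[(2S,3S)-3-ethenyl-5,7-bis(methoxymethoxy)-2-methyl-3,4-dihydro-2H-1-benzopyran-2-yl]ethyl}-3,3-dimethylcyclobutyl]ethenyl trifluoromethanesulfonate, via potassium enolate 27 (not isolated)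
Conditions: KN(SiMe3)2, THF, −78 °C; then PhNTf2, −78 → 0 °C
Reagents that add atoms: N-phenylbis(trifluoromethanesulfonimide), O=S(=O)(N(c1ccccc1)S(=O)(=O)C(F)(F)F)C(F)(F)F
Why: Kinetic deprotonation at the methyl group (the cyclobutyl α-hydrogen is hindered and would give a strained exocyclic enolate) and O-sulfonylation give the 2-alkenyl triflate without any electrophilic halogen; C9 is not epimerised.

Step 17
Reactants: 28 vinyl chroman with cyclobutyl enol triflate (ring-closure precursor)
Product: 30 caryophyllane-fused 5,7-bis(methoxymethoxy)chroman (1R,4S,5R,9S; nine-membered ring B with C8 methylene and trans-fused dimethylcyclobutane), via alkyl-9-BBN 29 (not isolated)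
Conditions: 9-BBN (2.5 equiv), THF, rt → 40 °C; then slow addition (12 h) to PdCl2(dppf) (20 mol %), AsPh3, Cs2CO3, DMF–THF–H2O, 50 °C (final 1 mM)
Reagents that add atoms: none
Why: 9-BBN adds its boron to the terminal carbon (C7) of the monosubstituted alkene; base converts the trialkylborane into a borate, which transmetallates to the alkenylpalladium triflate formed by oxidative addition of zerovalent palladium into the C8–O bond, and reductive elimination forms the C7–C8 bond. The closest known reaction type is the B-alkyl Suzuki–Miyaura macrocyclisation of an ω-borylalkyl alkenyl (pseudo)halide, used here at the small end of its ring-size range. Ring B closes as a nine-membered carbocycle by an intramolecular sp3–sp2 coupling that is exo with respect to the alkenylpalladium unit, so the methylene stays exocyclic and nothing has to be removed afterwards. No stereocentre is formed, and C9 has no adjacent carbonyl and cannot epimerise. The step needs hydroboration at the vinyl group only, which the substrate secures because it has no carbonyl or hydroxyl group and its other alkene is a 1,1-disubstituted, electron-poor enol triflate that 9-BBN does not attack. It also needs cyclisation over oligomerisation, which is served by slow addition into a dilute catalyst solution and by the rigidity of the tether, held on one side by the chroman (C4 and C5 substituents gauche) and on the other by the trans-cyclobutane.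

Step 18
Reactants: 30 bis-MOM tetracycle; 31 isobutyryl chloride (2-methylpropanoyl chloride)
Product: 33 6-(2-methylpropanoyl) derivative of 30 (acyl group on the arene carbon between the two methoxymethoxy groups), via C6-aryllithium 32 (not isolated)
Conditions: n-BuLi, TMEDA, THF, 0 °C; then 31, −78 °C
Reagents that add atoms: none
Why: Directed ortho-metalation at the arene carbon flanked by both acetal oxygens (double chelation; the other free position has one acetal neighbour and the hindered ring oxygen), followed by acylation; the di-ortho-substituted aryl ketone should resist a second addition.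

Step 19
Reactants: 33 bis-MOM aryl ketone
Product: 34 5,7-dihydroxy-6-(2-methylpropanoyl) chroman of the caryophyllane tetracycle (both methoxymethyl groups removed)
Conditions: HCl (0.5 M), MeOH, 0 °C → rt
Reagents that add atoms: none
Why: Acid-catalysed acetal exchange with methanol; acetals ortho to an aryl ketone cleave under mild conditions that should leave the exocyclic alkene, the cyclobutane and the tertiary ether untouched.

Step 20
Reactants: 34 acylphloroglucinol chroman
Product: 36 CNP0497637.1 (target), via 8-methyl phenol 35 (not isolated)
Conditions: NaOMe (4 equiv), MeI (excess), MeOH, 0 °C → rt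
Reagents that add atoms: iodomethane, CI
Why: Two successive C-methylations of the acylphloroglucinol phenoxide at its only unsubstituted ring carbon (C8); the second one dearomatises ring D to the enolised β-triketone, as in the known gem-dimethylation of acylphloroglucinols, and the protic solvent favours C- over O-alkylation.

## Compound list

1 | (S)-5-(hydroxymethyl)furan-2(5H)-one | OC[C@H]1OC(=O)C=C1 | starting material
2 | [(2S)-5-oxo-2,5-dihydrofuran-2-yl]methyl 4-methylbenzenesulfonate | Cc1ccc(cc1)S(=O)(=O)OC[C@H]1OC(=O)C=C1 | intermediate
3 | isobutylene (2-methylpropene) | C=C(C)C | starting material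
4 | [(1R,4S,5R)-6,6-dimethyl-2-oxo-3-oxabicyclo[3.2.0]heptan-4-yl]methyl 4-methylbenzenesulfonate | O=C1O[C@H](COS(=O)(=O)c3ccc(C)cc3)[C@@H]2[C@H]1CC2(C)C | intermediate
5 | (1R,4S,5R)-4-(iodomethyl)-6,6-dimethyl-3-oxabicyclo[3.2.0]heptan-2-one | O=C1O[C@H](CI)[C@@H]2[C@H]1CC2(C)C | intermediate (not isolated)
6 | (1R,2R)-2-ethenyl-3,3-dimethylcyclobutane-1-carboxylic acid (cis) | OC(=O)[C@@H]1CC(C)(C)[C@@H]1C=C | intermediate
7 | (1R,2R)-2-ethenyl-3,3-dimethylcyclobutane-1-carbonyl chloride | ClC(=O)[C@@H]1CC(C)(C)[C@@H]1C=C | intermediate (not isolated)
8 | [(1R,2R)-2-ethenyl-3,3-dimethylcyclobutyl](morpholin-4-yl)methanone | O=C([C@@H]1CC(C)(C)[C@@H]1C=C)N1CCOCC1 | intermediate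
9 | 5-bromobenzene-1,3-diol | Oc1cc(O)cc(Br)c1 | starting material
10 | [(2-bromo-4,6-dihydroxyphenyl)methylidene]dimethylammonium chloride | C[N+](C)=Cc1c(O)cc(O)cc1Br.[Cl-] | intermediate (not isolated)
11 | 2-bromo-4,6-dihydroxybenzaldehyde | O=Cc1c(O)cc(O)cc1Br | intermediate
12 | 2-bromo-4,6-bis(methoxymethoxy)benzaldehyde | O=Cc1c(OCOC)cc(OCOC)cc1Br | intermediate
13 | [2-bromo-4,6-bis(methoxymethoxy)phenyl]methanol | OCc1c(OCOC)cc(OCOC)cc1Br | intermediate
14 | [2-bromo-4,6-bis(methoxymethoxy)phenyl]methyl methanesulfonate | CS(=O)(=O)OCc1c(OCOC)cc(OCOC)cc1Br | intermediate (not isolated)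
15 | 1-bromo-2-(chloromethyl)-3,5-bis(methoxymethoxy)benzene | ClCc1c(OCOC)cc(OCOC)cc1Br | intermediate
16 | 1-bromo-2-(but-2-yn-1-yl)-3,5-bis(methoxymethoxy)benzene | CC#CCc1c(OCOC)cc(OCOC)cc1Br | intermediate
17 | chloro[(2E)-4-[2-bromo-4,6-bis(methoxymethoxy)phenyl]but-2-en-2-yl]zirconocene | Cl[Zr](C1C=CC=C1)(C1C=CC=C1)/C(C)=C/Cc1c(OCOC)cc(OCOC)cc1Br | intermediate (not isolated)
18 | 1-bromo-2-[(2E)-3-iodobut-2-en-1-yl]-3,5-bis(methoxymethoxy)benzene | I/C(C)=C/Cc1c(OCOC)cc(OCOC)cc1Br | intermediate
19 | [(1R,2R)-2-[2-(9-borabicyclo[3.3.1]nonan-9-yl)ethyl]-3,3-dimethylcyclobutyl](morpholin-4-yl)methanone | O=C([C@@H]1CC(C)(C)[C@@H]1CCB1C2CCCC1CCC2)N1CCOCC1 | intermediate (not isolated)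
20 | [(1R,2R)-2-[(3E)-5-[2-bromo-4,6-bis(methoxymethoxy)phenyl]-3-methylpent-3-en-1-yl]-3,3-dimethylcyclobutyl](morpholin-4-yl)methanone | O=C([C@@H]1CC(C)(C)[C@@H]1CC/C(C)=C/Cc1c(OCOC)cc(OCOC)cc1Br)N1CCOCC1 | intermediate
21 | [(1R,2R)-2-{2-[(2S,3S)-3-{[2-bromo-4,6-bis(methoxymethoxy)phenyl]methyl}-2-methyloxiran-2-yl]ethyl}-3,3-dimethylcyclobutyl](morpholin-4-yl)methanone | O=C([C@@H]1CC(C)(C)[C@@H]1CC[C@]2(C)O[C@H]2Cc1c(OCOC)cc(OCOC)cc1Br)N1CCOCC1 | intermediate
22 | [(1R,2R)-2-[(3S,4S)-4-{[2-bromo-4,6-bis(methoxymethoxy)phenyl]methyl}-3-hydroxy-3-methylhex-5-en-1-yl]-3,3-dimethylcyclobutyl](morpholin-4-yl)methanone | O=C([C@@H]1CC(C)(C)[C@@H]1CC[C@](C)(O)[C@H](C=C)Cc1c(OCOC)cc(OCOC)cc1Br)N1CCOCC1 | intermediate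
23 | [(1R,2R)-2-{2-[(2S,3S)-3-ethenyl-5,7-bis(methoxymethoxy)-2-methyl-3,4-dihydro-2H-1-benzopyran-2-yl]ethyl}-3,3-dimethylcyclobutyl](morpholin-4-yl)methanone | C=C[C@@H]1Cc2c(OCOC)cc(OCOC)cc2O[C@@]1(C)CC[C@@H]1[C@H](C(=O)N2CCOCC2)CC1(C)C | intermediate
24 | lithium 1-(morpholin-4-yl)ethan-1-olate adduct of 23 (tetrahedral MeLi adduct at the amide carbon) | C=C[C@@H]1Cc2c(OCOC)cc(OCOC)cc2O[C@@]1(C)CC[C@@H]1[C@H](C(C)([O-])N2CCOCC2)CC1(C)C.[Li+] | intermediate (not isolated)
25 | 1-[(1R,2R)-2-{2-[(2S,3S)-3-ethenyl-5,7-bis(methoxymethoxy)-2-methyl-3,4-dihydro-2H-1-benzopyran-2-yl]ethyl}-3,3-dimethylcyclobutyl]ethan-1-one (cis) | C=C[C@@H]1Cc2c(OCOC)cc(OCOC)cc2O[C@@]1(C)CC[C@@H]1[C@H](C(C)=O)CC1(C)C | intermediate (not isolated)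
26 | 1-[(1S,2R)-2-{2-[(2S,3S)-3-ethenyl-5,7-bis(methoxymethoxy)-2-methyl-3,4-dihydro-2H-1-benzopyran-2-yl]ethyl}-3,3-dimethylcyclobutyl]ethan-1-one (trans) | C=C[C@@H]1Cc2c(OCOC)cc(OCOC)cc2O[C@@]1(C)CC[C@@H]1[C@@H](C(C)=O)CC1(C)C | intermediate
27 | potassium enolate of 26 (terminal ethen-1-olate) | C=C[C@@H]1Cc2c(OCOC)cc(OCOC)cc2O[C@@]1(C)CC[C@@H]1[C@@H](C(=C)[O-])CC1(C)C.[K+] | intermediate (not isolated)
28 | 1-[(1S,2R)-2-{2-[(2S,3S)-3-ethenyl-5,7-bis(methoxymethoxy)-2-methyl-3,4-dihydro-2H-1-benzopyran-2-yl]ethyl}-3,3-dimethylcyclobutyl]ethenyl trifluoromethanesulfonate | C=C[C@@H]1Cc2c(OCOC)cc(OCOC)cc2O[C@@]1(C)CC[C@@H]1[C@@H](C(=C)OS(=O)(=O)C(F)(F)F)CC1(C)C | intermediate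
29 | 28 with the ethenyl group replaced by 2-(9-borabicyclo[3.3.1]nonan-9-yl)ethyl | B1(CC[C@@H]2Cc3c(OCOC)cc(OCOC)cc3O[C@@]2(C)CC[C@@H]2[C@@H](C(=C)OS(=O)(=O)C(F)(F)F)CC2(C)C)C2CCCC1CCC2 | intermediate (not isolated)
30 | caryophyllane-fused 5,7-bis(methoxymethoxy)chroman, (1R,4S,5R,9S) in caryophyllane numbering: 2-methylchroman whose C2–C3 bond is C4–C5 of a nine-membered ring bearing the C8 methylene and the trans-fused 11,11-dimethylcyclobutane | C=C1CC[C@@H]2Cc3c(OCOC)cc(OCOC)cc3O[C@@]2(C)CC[C@@H]2[C@@H]1CC2(C)C | intermediate
31 | isobutyryl chloride (2-methylpropanoyl chloride) | CC(C)C(=O)Cl | starting material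
32 | C6-lithio derivative of 30 (lithium on the arene carbon between the two methoxymethoxy groups) | C=C1CC[C@@H]2Cc3c(OCOC)c([Li])c(OCOC)cc3O[C@@]2(C)CC[C@@H]2[C@@H]1CC2(C)C | intermediate (not isolated)
33 | 6-(2-methylpropanoyl) derivative of 30 | C=C1CC[C@@H]2Cc3c(OCOC)c(C(=O)C(C)C)c(OCOC)cc3O[C@@]2(C)CC[C@@H]2[C@@H]1CC2(C)C | intermediate
34 | 5,7-dihydroxy-6-(2-methylpropanoyl) chroman of the caryophyllane tetracycle | C=C1CC[C@@H]2Cc3c(O)c(C(=O)C(C)C)c(O)cc3O[C@@]2(C)CC[C@@H]2[C@@H]1CC2(C)C | intermediate
35 | 8-methyl derivative of 34 | C=C1CC[C@@H]2Cc3c(O)c(C(=O)C(C)C)c(O)c(C)c3O[C@@]2(C)CC[C@@H]2[C@@H]1CC2(C)C | intermediate (not isolated)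
36 | CNP0497637.1 | C=C1CC[C@@H]2CC3=C(O[C@@]2(C)CC[C@@H]2[C@@H]1CC2(C)C)C(C)(C)C(=O)C(C(=O)C(C)C)=C3O | target

## Step count and least certain steps

Total: 20 steps. Longest linear sequence: 16 steps (9 → 36, steps 5–20); the cyclobutane branch from 1 joins after 4 steps (14 steps from 1 to 36).

**Step 17 (key step).** The most likely failure is intermolecular coupling and protodeboronation or β-hydride elimination overtaking the slow, strained nine-membered transmetalation and reductive elimination. The fallback sets out from 28 and returns at 30, making the same C7–C8 bond by a polar ring closure. Hydroboration–oxidation of the vinyl group of 28 (9-BBN; NaBO3·4H2O) would give the primary alcohol F1, and Dess–Martin oxidation the aldehyde F2. An intramolecular Nozaki–Hiyama–Kishi reaction of the alkenyl triflate with the aldehyde (CrCl2, NiCl2 cat., DMF, high dilution) would close ring B as the C7 allylic alcohol F3 (either C7 epimer serves). This would be converted into the methyl carbonate F4 (ClCO2Me, pyridine). Palladium-catalysed formate reduction (Pd(OAc)2, PBu3, HCO2NH4) delivers hydride to the more substituted allyl terminus, keeps the alkene exocyclic and returns 30.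

**Step 13.** The most likely failure is that SN2 attack at the shielded secondary epoxide carbon is too slow. BF3-induced rearrangement of the epoxide (hydride shift to a ketone) or participation of the neighbouring ortho acetal oxygen (cyclisation with loss of a methoxymethyl group) would then take over. The fallback sets out from 21 and returns at 22, using a small sp nucleophile without a Lewis acid. Lithium acetylide–ethylenediamine complex in DMSO (rt → 45 °C) should open the epoxide at the secondary carbon with inversion to the homopropargylic tertiary alcohol F5. Semi-hydrogenation (H2, Pd/CaCO3 poisoned with Pb(OAc)2, quinoline) then gives 22.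

**Step 14.** The most likely failure is slow C–O bond formation at the hindered tertiary alkoxide, with hydrodebromination or base-induced retro-allylation of the homoallylic alkoxide competing at 110 °C. The fallback sets out from 22 and returns at 23, replacing copper coupling by elimination–addition. LiTMP (lithium 2,2,6,6-tetramethylpiperidide, 3 equiv, THF, −78 → 0 °C) removes the ring hydrogen between bromine and the acetal oxygen, and loss of bromide gives an aryne. The tethered alkoxide adds at the distal aryne carbon, the site favoured by the adjacent acetal oxygen and enforced by six-membered ring formation, to give 23. No new isolated compound is involved (F0).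

**Step 18.** The most likely failure is loss of site selectivity in the lithiation, with C8 competing with C6 and leading to the regioisomeric ketone. The fallback sets out from 30 and returns at 34, with acylation directed by a free phenol instead of by lithiation. Acidic methanolysis of both acetals of 30 would give the chroman-5,7-diol F6. The C7 hydroxyl has no ortho substituent and should be silylated selectively (t-BuPh2SiCl, imidazole) to the C7 silyl ether F7. Ortho-acylation of the bromomagnesium phenoxide of the remaining C5 hydroxyl (EtMgBr, then 31, toluene) can occur only at C6, its single free ortho position, and gives the ketone F8. Bu4NF then gives 34.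

## Further compounds

F1 | step 17 | 28 with the ethenyl group replaced by 2-hydroxyethyl | OCC[C@@H]1Cc2c(OCOC)cc(OCOC)cc2O[C@@]1(C)CC[C@@H]1[C@@H](C(=C)OS(=O)(=O)C(F)(F)F)CC1(C)C
F2 | step 17 | 28 with the ethenyl group replaced by 2-oxoethyl | O=CC[C@@H]1Cc2c(OCOC)cc(OCOC)cc2O[C@@]1(C)CC[C@@H]1[C@@H](C(=C)OS(=O)(=O)C(F)(F)F)CC1(C)C
F3 | step 17 | 7-hydroxy derivative of 30 (allylic alcohol on the ring-B carbon next to the methylene-bearing carbon, epimer mixture) | C=C1C(O)C[C@@H]2Cc3c(OCOC)cc(OCOC)cc3O[C@@]2(C)CC[C@@H]2[C@@H]1CC2(C)C
F4 | step 17 | methyl carbonate of F3 | C=C1C(OC(=O)OC)C[C@@H]2Cc3c(OCOC)cc(OCOC)cc3O[C@@]2(C)CC[C@@H]2[C@@H]1CC2(C)C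
F5 | step 13 | [(1R,2R)-2-[(3S,4S)-4-{[2-bromo-4,6-bis(methoxymethoxy)phenyl]methyl}-3-hydroxy-3-methylhex-5-yn-1-yl]-3,3-dimethylcyclobutyl](morpholin-4-yl)methanone | O=C([C@@H]1CC(C)(C)[C@@H]1CC[C@](C)(O)[C@H](C#C)Cc1c(OCOC)cc(OCOC)cc1Br)N1CCOCC1
F0 | step 14 | none | none
F6 | step 18 | 5,7-dihydroxy chroman of the caryophyllane tetracycle (30 without its methoxymethyl groups) | C=C1CC[C@@H]2Cc3c(O)cc(O)cc3O[C@@]2(C)CC[C@@H]2[C@@H]1CC2(C)C
F7 | step 18 | 7-O-(tert-butyldiphenylsilyl) ether of F6 | C=C1CC[C@@H]2Cc3c(O)cc(O[Si](c4ccccc4)(c5ccccc5)C(C)(C)C)cc3O[C@@]2(C)CC[C@@H]2[C@@H]1CC2(C)C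
F8 | step 18 | 6-(2-methylpropanoyl) derivative of F7 | C=C1CC[C@@H]2Cc3c(O)c(C(=O)C(C)C)c(O[Si](c4ccccc4)(c5ccccc5)C(C)(C)C)cc3O[C@@]2(C)CC[C@@H]2[C@@H]1CC2(C)C
A1 | alternative 1 | 2H-pyran with the ring-fusion C5=CH double bond (product of the Knoevenagel/oxa-6π step) | C=C1CCC2=CC3=C(O[C@@]2(C)CC[C@@H]2[C@@H]1CC2(C)C)C(C)(C)C(=O)C(C(=O)C(C)C)=C3O
A2 | alternative 1 | (1R,9S)-4,11,11-trimethyl-8-methylidenebicyclo[7.2.0]undec-4-ene-5-carbaldehyde (ring-B enal, alkene geometry as in A4) | C=C1CC/C(C=O)=C(C)/CC[C@@H]2[C@@H]1CC2(C)C
A3 | alternative 1 | 2,2-dimethyl-4-(2-methylpropanoyl)cyclohexane-1,3,5-trione | CC(C)C(=O)C1C(=O)CC(=O)C(C)(C)C1=O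
A4 | alternative 1 | (−)-β-caryophyllene | C=C1CC/C=C(C)/CC[C@@H]2[C@@H]1CC2(C)C
A5 | alternative 2 | 3-allyl-5,7-bis(methoxymethoxy)-2-methyl-2-(4-methylpent-3-en-1-yl)chroman-4-one (allyl trans to the pentenyl chain) | C=CC[C@@H]1C(=O)c2c(OCOC)cc(OCOC)cc2O[C@@]1(C)CCC=C(C)C
A6 | alternative 2 | 5,7-bis(methoxymethoxy)-2-methyl-4H-chromen-4-one | Cc1cc(=O)c2c(OCOC)cc(OCOC)cc2o1
A7 | alternative 2 | (4-methylpent-3-en-1-yl)magnesium bromide | CC(C)=CCC[Mg]Br
A8 | alternative 2 | allyl bromide | C=CCBr
A9 | alternative 3 | cyclobutane-fused ring-B ketone (bis-MOM chroman, C8 ketone) | O=C1CC[C@@H]2Cc3c(OCOC)cc(OCOC)cc3O[C@@]2(C)CC[C@@H]2[C@@H]1CC2(C)C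
A10 | alternative 3 | cis nine-membered ring enone fused to the bis-MOM chroman | O=C1CC[C@@H]2Cc3c(OCOC)cc(OCOC)cc3O[C@@]2(C)CC/C=C\1
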